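## Retrosynthetic overview

1. Feature (flavone numbering, primed piperidine atoms, used for all intermediates): C2' of the piperidine ring is bonded to C6 of ring A, N1' and C3'. C6 lies between the oxygen-bearing C5 and C7, with O1 (on C8a) para to it. A free phenolic oxygen ortho to C6 can bind a vinylboron reagent and pass the vinyl group to an iminium carbon at C2'.
2. Disconnections: ring C (C4a–C4, C4–C3, O1–C2) by carbonylative annulation of an ortho-iodophenyl acetate with phenylacetylene and CO. Piperidine C3'–C4' by ring-closing metathesis. C2'–N1', C2'–C3' and the stereocentre by an enantioselective Petasis reaction of a salicylaldehyde, N-methylbut-3-en-1-amine and a vinylboronic ester.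
3. Regiocontrol: only the para oxygen carries benzyl, and it becomes O1. Both ortho oxygens end up as methyl ethers, so the two free positions of ring A are equivalent and only the 6-substituted flavone can form.
4. Ring order: ring A and phenyl ring B are bought, the piperidine ring is closed in step 5 and ring C in step 9. The methyl ethers are removed last.

Key step: step 3

Assumption: the (R)-biphenol is taken to give the R configuration at C2'; the sense of induction has to be checked on the three-component product, and the equally available (S)-biphenol is used if it proves opposite.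

## Route

Step 1
Reactants: 1 4-hydroxy-2,6-dimethoxybenzaldehyde; 2 benzyl bromide
Product: 3 4-(benzyloxy)-2,6-dimethoxybenzaldehyde
Conditions: K2CO3 (1.5 equiv), DMF, rt
Reagents that add atoms: benzyl bromide BrCc1ccccc1
Why: Williamson ether synthesis on the only free hydroxyl group, whose phenoxide (para to the formyl group) forms readily with K2CO3, so no selectivity question arises.

Step 2
Reactants: 3 4-(benzyloxy)-2,6-dimethoxybenzaldehyde
Product: 4 4-(benzyloxy)-2-hydroxy-6-methoxybenzaldehyde
Conditions: MgI2·OEt2 (1.2 equiv), toluene, 80 °C; then 1 M HCl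
Reagents that add atoms: none
Why: Chelation-controlled ether cleavage in which magnesium binds the formyl oxygen and one ortho methoxy oxygen and iodide removes that methyl group by SN2, while the phenolate chelate resists a second cleavage, the unchelated para benzyl ether is left alone, and the equivalence of the two methoxy groups allows only one product.

Step 3
Reactants: 4 4-(benzyloxy)-2-hydroxy-6-methoxybenzaldehyde; 5 N-methylbut-3-en-1-amine; 6 dibutyl vinylboronate
Product: 10 5-(benzyloxy)-2-{(1R)-1-[but-3-en-1-yl(methyl)amino]prop-2-en-1-yl}-3-methoxyphenol, via chiral vinylboronate 7 (not isolated), via iminium phenolate 8 (not isolated), via tetracoordinate boronate 9 (not isolated)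
Conditions: 4 + 5 (1.2 equiv), 4 Å MS, toluene, rt; then (R)-3,3'-dibromo-1,1'-bi-2-naphthol (20 mol %), 6 (1.5 equiv), 0 → 25 °C; aqueous work-up
Reagents that add atoms: N-methylbut-3-en-1-amine CNCCC=C; dibutyl vinylboronate C=CB(OCCCC)OCCCC
Why: Amine 5 condenses with aldehyde 4 to the iminium phenolate 8 (the sieves take up the water), the biphenol displaces both butoxy groups of 6 to give the cyclic boronate 7, the phenoxide oxygen of 8 binds the boron of 7 to give the tetracoordinate boronate 9, and the vinyl group migrates from boron to the iminium carbon through a six-membered cyclic transition state, so that C2'–N1' and then C2'–C3' are formed. The closest known reaction type is the chiral-diol-catalysed Petasis borono-Mannich reaction of salicylaldehydes, secondary amines and alkenylboronic esters, used here on a doubly ortho-oxygenated aldehyde. No ring is closed; the step only places the vinyl and butenyl groups that close the piperidine ring in step 5. C2' is set by the axially chiral biphenol on boron, which in 9 leaves one face of the iminium ion open to the migrating vinyl group (R expected, see the assumption). The step needs enantioface selectivity, which rests on 7 being a stronger Lewis acid than 6 and on fast ligand exchange (the reason for the dibutyl ester rather than the exchange-inert pinacol ester), and it needs reactivity at a hindered, electron-rich iminium carbon, which the phenoxide ortho to C6 secures by making the transfer intramolecular. The mixture is kept at or below 25 °C and 10 is carried on at once, because loss of the amine through an ortho-quinone methide would erode the enantiomeric purity and open the way to a 2H-chromene.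

Step 4
Reactants: 10 5-(benzyloxy)-2-{(1R)-1-[but-3-en-1-yl(methyl)amino]prop-2-en-1-yl}-3-methoxyphenol
Product: 11 N-{(1R)-1-[4-(benzyloxy)-2,6-dimethoxyphenyl]prop-2-en-1-yl}-N-methylbut-3-en-1-amine
Conditions: MeOH (3 equiv), PPh3 (1.5 equiv), DIAD (1.5 equiv), THF, 0 °C → rt
Reagents that add atoms: methanol CO
Why: Mitsunobu etherification methylates only the acidic phenol through its ion pair with the methoxyphosphonium ion, so N1' is not quaternised as it could be with MeI, the cold neutral medium leaves C2' untouched, and capping this oxygen both shuts the ortho-quinone methide pathway and makes the two ortho oxygens alike.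

Step 5
Reactants: 11 N-{(1R)-1-[4-(benzyloxy)-2,6-dimethoxyphenyl]prop-2-en-1-yl}-N-methylbut-3-en-1-amine
Product: 14 (6R)-6-[4-(benzyloxy)-2,6-dimethoxyphenyl]-1-methyl-1,2,3,6-tetrahydropyridine, via diene ammonium tosylate 12 (not isolated), via tetrahydropyridinium tosylate 13 (not isolated)
Conditions: TsOH·H2O (1.0 equiv), CH2Cl2, rt; second-generation Grubbs catalyst RuCl2(=CHPh)(PCy3)(SIMes) (5 mol %), 0.01 M, 40 °C; then 1 M NaOH
Reagents that add atoms: none
Why: Ring-closing metathesis of two monosubstituted alkenes to a six-membered ring (C3'=C4'), driven by loss of ethene, in which protonation keeps the nitrogen lone pair off ruthenium, the catalyst should load on the unhindered butenyl end and close onto the vinyl group, and exactly one equivalent of acid in a non-ionising solvent avoids ionisation of the benzylic and allylic C2'–N1' bond, so C2' stays R.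

Step 6
Reactants: 14 (6R)-6-[4-(benzyloxy)-2,6-dimethoxyphenyl]-1-methyl-1,2,3,6-tetrahydropyridine
Product: 15 3,5-dimethoxy-4-[(2R)-1-methylpiperidin-2-yl]phenol
Conditions: H2 (1 atm), Pd/C (10 wt % Pd), MeOH, rt
Reagents that add atoms: none
Why: Heterogeneous hydrogenation saturates the disubstituted C3'=C4' alkene and hydrogenolyses the O-benzyl ether in one operation, while the endocyclic C2'–N1' bond, buried between two ortho methoxy groups, should resist hydrogenolysis in neutral methanol and C2' takes no part.

Step 7
Reactants: 15 3,5-dimethoxy-4-[(2R)-1-methylpiperidin-2-yl]phenol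
Product: 18 2-iodo-3,5-dimethoxy-4-[(2R)-1-methylpiperidin-2-yl]phenol, via piperidinium trifluoroacetate 16 (not isolated), via iodinated piperidinium trifluoroacetate 17 (not isolated)
Conditions: TFA (1.1 equiv), MeCN, −20 °C; NIS (1.0 equiv), −20 → 0 °C; then aq NaHCO3
Reagents that add atoms: N-iodosuccinimide O=C1CCC(=O)N1I
Why: Electrophilic aromatic iodination in which the two free positions of ring A are interconverted by rotation about C6–C2' and each is ortho to the free hydroxyl and ortho or para to a methoxy group, so only one mono-iodide can form, prior protonation to 16 shields N1' from oxidation by the N-iodoimide, and one equivalent of reagent at low temperature should hold back a second iodination.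

Step 8
Reactants: 18 2-iodo-3,5-dimethoxy-4-[(2R)-1-methylpiperidin-2-yl]phenol
Product: 19 2-iodo-3,5-dimethoxy-4-[(2R)-1-methylpiperidin-2-yl]phenyl acetate
Conditions: Ac2O (1.5 equiv), pyridine, 0 °C → rt
Reagents that add atoms: acetic anhydride CC(=O)OC(C)=O
Why: Ordinary O-acetylation of a phenol, which masks the oxygen para to C6 so that no para-quinone methide can form by loss of the amine in the basic next step and which makes the aryl iodide less electron-rich for oxidative addition.

Step 9
Reactants: 19 2-iodo-3,5-dimethoxy-4-[(2R)-1-methylpiperidin-2-yl]phenyl acetate; 20 phenylacetylene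
Product: 23 5,7-dimethoxy-6-[(2R)-1-methylpiperidin-2-yl]-2-phenyl-4H-chromen-4-one, via alkynone 21 (not isolated), via enaminone 22 (not isolated)
Conditions: 20 (1.5 equiv), CO (1 atm), PdCl2(PPh3)2 (5 mol %), dppp (5 mol %), thiourea (5 mol %), DBU (2 equiv), Et2NH, 40 °C
Reagents that add atoms: phenylacetylene C#Cc1ccccc1; carbon monoxide [C-]#[O+]
Why: Carbonylative Sonogashira-type coupling (oxidative addition of zerovalent palladium into C–I, CO insertion, alkynylation) gives alkynone 21, diethylamine adds to the ynone and cleaves the acetate to give enaminone 22, and the freed phenol displaces the amine at C2 in a 6-endo sense, so the flavone rather than the aurone should form, with the C5 methyl ether blocking closure onto the other ortho oxygen and 40 °C sparing C2'.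

Step 10
Reactants: 23 5,7-dimethoxy-6-[(2R)-1-methylpiperidin-2-yl]-2-phenyl-4H-chromen-4-one
Product: 24 5,7-dihydroxy-6-[(2R)-1-methylpiperidin-2-yl]-2-phenyl-4H-chromen-4-one
Conditions: BBr3 (6 equiv), CH2Cl2, −78 °C → rt; poured into ice-cold aq NaHCO3
Reagents that add atoms: none
Why: Lewis-acid cleavage of aryl methyl ethers in which the C5 ether is activated by chelation to the C4 carbonyl and the C7 ether falls to the excess reagent (one equivalent each is held by N1' and C4=O), the boron-bound oxygens are poor donors so that heterolysis of C2'–N1' is disfavoured, and the cold aprotic medium avoids the ring C opening and reclosure (Wessely–Moser rearrangement) that hot protic acids could cause.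

## Compound list

1 | 4-hydroxy-2,6-dimethoxybenzaldehyde | COc1cc(O)cc(OC)c1C=O | starting material
2 | benzyl bromide | BrCc1ccccc1 | starting material
3 | 4-(benzyloxy)-2,6-dimethoxybenzaldehyde | COc1cc(OCc2ccccc2)cc(OC)c1C=O | intermediate
4 | 4-(benzyloxy)-2-hydroxy-6-methoxybenzaldehyde | COc1cc(OCc2ccccc2)cc(O)c1C=O | intermediate
5 | N-methylbut-3-en-1-amine | CNCCC=C | starting material
6 | dibutyl vinylboronate | C=CB(OCCCC)OCCCC | starting material
7 | (R)-3,3'-dibromo-1,1'-binaphthalene-2,2'-diyl vinylboronate (axial chirality R, not expressible in SMILES) | C=CB1Oc2c(Br)cc3ccccc3c2-c2c(O1)c(Br)cc1ccccc21 | intermediate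
8 | 5-(benzyloxy)-2-{[but-3-en-1-yl(methyl)iminio]methyl}-3-methoxyphenolate | C=CCC[N+](C)=Cc1c([O-])cc(OCc2ccccc2)cc1OC | intermediate
9 | tetracoordinate boronate from 7 and 8 (boron bound to vinyl, both biphenol oxygens and the phenoxide oxygen; iminium ion intact) | C=C[B-]1(Oc2cc(OCc3ccccc3)cc(OC)c2C=[N+](C)CCC=C)Oc2c(Br)cc3ccccc3c2-c2c(O1)c(Br)cc1ccccc21 | intermediate
10 | 5-(benzyloxy)-2-{(1R)-1-[but-3-en-1-yl(methyl)amino]prop-2-en-1-yl}-3-methoxyphenol | C=C[C@@H](N(C)CCC=C)c1c(O)cc(OCc2ccccc2)cc1OC | intermediate
11 | N-{(1R)-1-[4-(benzyloxy)-2,6-dimethoxyphenyl]prop-2-en-1-yl}-N-methylbut-3-en-1-amine | C=C[C@@H](N(C)CCC=C)c1c(OC)cc(OCc2ccccc2)cc1OC | intermediate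
12 | 4-methylbenzenesulfonate salt of 11 | C=C[C@@H]([NH+](C)CCC=C)c1c(OC)cc(OCc2ccccc2)cc1OC.Cc1ccc(cc1)S(=O)(=O)[O-] | intermediate
13 | 4-methylbenzenesulfonate salt of 14 | C[NH+]1CCC=C[C@@H]1c1c(OC)cc(OCc2ccccc2)cc1OC.Cc1ccc(cc1)S(=O)(=O)[O-] | intermediate
14 | (6R)-6-[4-(benzyloxy)-2,6-dimethoxyphenyl]-1-methyl-1,2,3,6-tetrahydropyridine | CN1CCC=C[C@@H]1c1c(OC)cc(OCc2ccccc2)cc1OC | intermediate
15 | 3,5-dimethoxy-4-[(2R)-1-methylpiperidin-2-yl]phenol | CN1CCCC[C@@H]1c1c(OC)cc(O)cc1OC | intermediate
16 | trifluoroacetate salt of 15 | C[NH+]1CCCC[C@@H]1c1c(OC)cc(O)cc1OC.[O-]C(=O)C(F)(F)F | intermediate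
17 | trifluoroacetate salt of 18 | C[NH+]1CCCC[C@@H]1c1c(OC)cc(O)c(I)c1OC.[O-]C(=O)C(F)(F)F | intermediate
18 | 2-iodo-3,5-dimethoxy-4-[(2R)-1-methylpiperidin-2-yl]phenol | CN1CCCC[C@@H]1c1c(OC)cc(O)c(I)c1OC | intermediate
19 | 2-iodo-3,5-dimethoxy-4-[(2R)-1-methylpiperidin-2-yl]phenyl acetate | CN1CCCC[C@@H]1c1c(OC)cc(OC(C)=O)c(I)c1OC | intermediate
20 | phenylacetylene | C#Cc1ccccc1 | starting material
21 | 3,5-dimethoxy-4-[(2R)-1-methylpiperidin-2-yl]-2-(3-phenylprop-2-ynoyl)phenyl acetate | CN1CCCC[C@@H]1c1c(OC)cc(OC(C)=O)c(C(=O)C#Cc2ccccc2)c1OC | intermediate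
22 | 3-(diethylamino)-1-{6-hydroxy-2,4-dimethoxy-3-[(2R)-1-methylpiperidin-2-yl]phenyl}-3-phenylprop-2-en-1-one | CN1CCCC[C@@H]1c1c(OC)cc(O)c(C(=O)C=C(N(CC)CC)c2ccccc2)c1OC | intermediate
23 | 5,7-dimethoxy-6-[(2R)-1-methylpiperidin-2-yl]-2-phenyl-4H-chromen-4-one | CN1CCCC[C@@H]1c1c(OC)cc2oc(-c3ccccc3)cc(=O)c2c1OC | intermediate
24 | 5,7-dihydroxy-6-[(2R)-1-methylpiperidin-2-yl]-2-phenyl-4H-chromen-4-one | CN1CCCC[C@@H]1c1c(O)cc2oc(-c3ccccc3)cc(=O)c2c1O | target

## Step count and risks

Total step count: 10. Longest linear sequence: 10 steps (from 1).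

**Step 3.**
- Risk: iminium formation and vinyl transfer may be slow on the doubly ortho-substituted, electron-rich aldehyde. Facial selectivity may be poor if the uncatalysed transfer from 6 keeps pace with the transfer from 7. The product may also lose its amine on standing.
- Fallback: auxiliary control replaces catalyst control, and no free phenol is involved. It sets out from 3 and comes back at 11.
- Aldehyde 3 is condensed with (S)-2-methylpropane-2-sulfinamide (Ti(OEt)4, THF, 60 °C) to (S)-N-{(E)-[4-(benzyloxy)-2,6-dimethoxyphenyl]methylidene}-2-methylpropane-2-sulfinamide F1.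
- CH2=CHMgBr in CH2Cl2 at −48 °C should add through the magnesium-chelated chair to the Re face. This gives (S)-N-{(1R)-1-[4-(benzyloxy)-2,6-dimethoxyphenyl]prop-2-en-1-yl}-2-methylpropane-2-sulfinamide F2. Its minor diastereomer can be removed by chromatography, and the other sulfinamide antipode is available if the ortho methoxy groups reverse the facial sense.
- N-Methylation (LiN(SiMe3)2, MeI, THF, 0 °C) gives (S)-N-{(1R)-1-[4-(benzyloxy)-2,6-dimethoxyphenyl]prop-2-en-1-yl}-N,2-dimethylpropane-2-sulfinamide F3.
- HCl in MeOH at 0 °C removes the sulfinyl group and gives (1R)-1-[4-(benzyloxy)-2,6-dimethoxyphenyl]-N-methylprop-2-en-1-amine F4.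
- Alkylation with 4-bromobut-1-ene (K2CO3, NaI, MeCN, 60 °C) gives 11.

**Step 9.**
- Risk: oxidative addition may be sluggish at an iodide flanked by two oxygen substituents. Alkynylation may outrun CO uptake, diethylamine may capture the acylpalladium species, and closure may go 5-exo.
- Fallback: classical acylation chemistry replaces palladium. It sets out from 15 and comes back at 23, so steps 7 and 8 are not needed.
- Phenol 15 is C-acetylated at one of its two equivalent free positions (Ac2O, BF3·OEt2, 0 °C → rt; O-acetylation followed by a Fries-type shift) to 1-{6-hydroxy-2,4-dimethoxy-3-[(2R)-1-methylpiperidin-2-yl]phenyl}ethan-1-one F5.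
- Its dianion (LiN(SiMe3)2, THF, −78 °C) is C-benzoylated with benzoyl chloride in a Claisen-type condensation to 1-{6-hydroxy-2,4-dimethoxy-3-[(2R)-1-methylpiperidin-2-yl]phenyl}-3-phenylpropane-1,3-dione F6.
- Cyclodehydration (catalytic H2SO4, AcOH, 60 °C) closes O1–C2 and gives 23.

**Step 10.**
- Risk: C2' may partly racemise by reversible heterolysis of the C2'–N1' bond, either while N1' is bound to boron or once the ortho oxygens are free. This is most likely if slow cleavage of the C7 ether forces long reaction times.
- Fallback: enantiomeric purity is restored by classical resolution instead of being preserved. It sets out from 23 and comes back at 24.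
- The ethers are cleaved to completion as in step 10. The crude base is then combined with O,O'-di-p-toluoyltartaric acid in EtOH (the enantiomer of the acid is chosen to give the less soluble salt of the R base).
- This gives (2R)-2-(5,7-dihydroxy-4-oxo-2-phenyl-4H-chromen-6-yl)-1-methylpiperidinium hydrogen O,O'-di-p-toluoyltartrate F7.
- The salt is recrystallised until its enantiomeric purity no longer rises, then partitioned between aq NaHCO3 and CH2Cl2 to return 24.

## Further compounds

F1 | step 3 | (S)-N-{(E)-[4-(benzyloxy)-2,6-dimethoxyphenyl]methylidene}-2-methylpropane-2-sulfinamide | CC(C)(C)[S@@](/N=C/c1c(OC)cc(OCc2ccccc2)cc1OC)=O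
F2 | step 3 | (S)-N-{(1R)-1-[4-(benzyloxy)-2,6-dimethoxyphenyl]prop-2-en-1-yl}-2-methylpropane-2-sulfinamide | C=C[C@@H](N[S@@](=O)C(C)(C)C)c1c(OC)cc(OCc2ccccc2)cc1OC
F3 | step 3 | (S)-N-{(1R)-1-[4-(benzyloxy)-2,6-dimethoxyphenyl]prop-2-en-1-yl}-N,2-dimethylpropane-2-sulfinamide | C=C[C@@H](N(C)[S@@](=O)C(C)(C)C)c1c(OC)cc(OCc2ccccc2)cc1OC
F4 | step 3 | (1R)-1-[4-(benzyloxy)-2,6-dimethoxyphenyl]-N-methylprop-2-en-1-amine | C=C[C@@H](NC)c1c(OC)cc(OCc2ccccc2)cc1OC
F5 | step 9 | 1-{6-hydroxy-2,4-dimethoxy-3-[(2R)-1-methylpiperidin-2-yl]phenyl}ethan-1-one | CN1CCCC[C@@H]1c1c(OC)cc(O)c(C(C)=O)c1OC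
F6 | step 9 | 1-{6-hydroxy-2,4-dimethoxy-3-[(2R)-1-methylpiperidin-2-yl]phenyl}-3-phenylpropane-1,3-dione | CN1CCCC[C@@H]1c1c(OC)cc(O)c(C(=O)CC(=O)c2ccccc2)c1OC
F7 | step 10 | (2R)-2-(5,7-dihydroxy-4-oxo-2-phenyl-4H-chromen-6-yl)-1-methylpiperidinium hydrogen O,O'-di-p-toluoyltartrate (the structure does not show the hand of the tartrate) | C[NH+]1CCCC[C@@H]1c1c(O)cc2oc(-c3ccccc3)cc(=O)c2c1O.OC(=O)C(OC(=O)c1ccc(C)cc1)C(OC(=O)c1ccc(C)cc1)C([O-])=O
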